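**Retrosynthetic overview**
- Target ⇐ E-selective Horner–Wadsworth–Emmons olefination of an α-phosphono-β-(3,4-dimethoxybenzyl)-γ-butyrolactone with O-TBS-vanillin, desilylated in the same pot (C=C made last).
- α-Phosphono lactone ⇐ Cu-catalysed homoconjugate opening of a cyclopropane-fused phosphono lactone at its CH2 by 3,4-dimethoxyphenylmagnesium bromide (benzylic C–C bond).
- Bicyclic phosphono lactone ⇐ (R)-epichlorohydrin + triethyl phosphonoacetate; the lone stereocentre comes from epichlorohydrin.
- Ring order: cyclopropane and γ-lactone close together in step 1 (the oxirane is consumed); the cyclopropane is opened in step 2; the lactone persists; both arenes are bought.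

Assumption: 5 (0.5 M in THF) and 7 are bought as catalogue reagents; each is otherwise one routine operation from 4-bromoveratrole/Mg or vanillin/TBSCl.

**Step 1**
Reactants: 1 (R)-epichlorohydrin; 2 triethyl phosphonoacetate
Product: 4 diethyl [(1R,5S)-2-oxo-3-oxabicyclo[3.1.0]hexan-1-yl]phosphonate, via epoxy phosphonoacetate 3 (not isolated)
Conditions: NaOEt (1.1 equiv), EtOH, 0 °C → reflux
Reagents that add atoms: none
Why: Proposed new method: the phosphonoacetate anion opens the oxirane of 1 at CH2, the chlorohydrin alkoxide recloses to epoxide 3 with loss of chloride, the re-formed stabilised carbanion closes the cyclopropane by 3-exo-tet attack with inversion at the epoxide CH (this sets the stereocentre, CH2O− ending cis to the ester and trans to the bulkier phosphonate), and the alkoxide lactonises with release of ethoxide, so cyclopropane and lactone form in one operation; the closest known reaction type is the double alkylation–lactonisation of malonate or arylacetonitrile anions with epichlorohydrin (same stereochemical course) together with the epoxide alkylation of phosphonoacetates to α-phosphono-γ-lactones.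

**Step 2**
Reactants: 4 diethyl [(1R,5S)-2-oxo-3-oxabicyclo[3.1.0]hexan-1-yl]phosphonate; 5 (3,4-dimethoxyphenyl)magnesium bromide
Product: 6 diethyl [(4S)-4-[(3,4-dimethoxyphenyl)methyl]-2-oxooxolan-3-yl]phosphonate (C3 epimers, trans major)
Conditions: 5 (1.5 equiv), CuI (10 mol%), THF, −30 → 0 °C; then 1 M HCl
Reagents that add atoms: none
Why: Copper-catalysed homoconjugate (SN2-type) addition of the aryl Grignard to the strained cyclopropane, doubly activated by the lactone C=O and the phosphonate, opens it at the unhindered CH2 and stops at the chelated phosphono-enolate, as is known for the ester analogue; the stereocentre is not involved (its descriptor becomes S only because the P-bearing carbon outranks CH2O).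

**Step 3**
Reactants: 6 diethyl [(4S)-4-[(3,4-dimethoxyphenyl)methyl]-2-oxooxolan-3-yl]phosphonate; 7 4-[(tert-butyldimethylsilyl)oxy]-3-methoxybenzaldehyde
Product: 9 (3E,4R)-4-[(3,4-dimethoxyphenyl)methyl]-3-[(4-hydroxy-3-methoxyphenyl)methylidene]oxolan-2-one, via TBS ether 8 (not isolated)
Conditions: NaH (1.1 equiv), THF, 0 °C → rt; then AcOH, TBAF, 0 °C
Reagents that add atoms: none
Why: Horner–Wadsworth–Emmons olefination, in which the sodium phosphono-enolate adds reversibly to the aryl aldehyde and collapses to the thermodynamically preferred E-arylidene (aryl anti to the lactone C=O), leaving the non-acidic C4 stereocentre untouched; buffered fluoride then cleaves the aryl silyl ether without isomerising the enoate.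

**Compound list**
1 | (R)-epichlorohydrin, (2R)-2-(chloromethyl)oxirane | ClC[C@H]1CO1 | starting material
2 | triethyl phosphonoacetate | CCOC(=O)CP(=O)(OCC)OCC | starting material
3 | ethyl 2-(diethoxyphosphoryl)-3-[(2R)-oxiran-2-yl]propanoate (C2 epimers) | CCOC(=O)C(C[C@@H]1CO1)P(=O)(OCC)OCC | intermediate
4 | diethyl [(1R,5S)-2-oxo-3-oxabicyclo[3.1.0]hexan-1-yl]phosphonate | O=C1OC[C@@H]2C[C@]12P(=O)(OCC)OCC | intermediate
5 | (3,4-dimethoxyphenyl)magnesium bromide | COc1ccc([Mg]Br)cc1OC | starting material
6 | diethyl [(4S)-4-[(3,4-dimethoxyphenyl)methyl]-2-oxooxolan-3-yl]phosphonate (C3 epimers) | CCOP(=O)(OCC)C1C(=O)OC[C@@H]1Cc1ccc(OC)c(OC)c1 | intermediate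
7 | 4-[(tert-butyldimethylsilyl)oxy]-3-methoxybenzaldehyde | COc1cc(C=O)ccc1O[Si](C)(C)C(C)(C)C | starting material
8 | (3E,4R)-3-[[4-[(tert-butyldimethylsilyl)oxy]-3-methoxyphenyl]methylidene]-4-[(3,4-dimethoxyphenyl)methyl]oxolan-2-one | COc1cc(/C=C2/C(=O)OC[C@@H]2Cc2ccc(OC)c(OC)c2)ccc1O[Si](C)(C)C(C)(C)C | intermediate
9 | (3E,4R)-4-[(3,4-dimethoxyphenyl)methyl]-3-[(4-hydroxy-3-methoxyphenyl)methylidene]oxolan-2-one | COc1cc(/C=C2/C(=O)OC[C@@H]2Cc2ccc(OC)c(OC)c2)ccc1O | target

**Total step count:** 3. **Longest linear sequence:** 3.

**Steps most likely to fail, with fallbacks**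

Step 1 is the riskiest. The unsymmetrical phosphonoacetate may close the cyclopropane with CH2O− cis to phosphorus, which cannot lactonise, or may stall at the γ-chloromethyl lactone. The fallback sets out from 1 and replaces the phosphonate handle by a carboxylate one. Dimethyl malonate with NaOMe in MeOH at reflux gives the well-precedented ester bicycle methyl (1S,5R)-2-oxo-3-oxabicyclo[3.1.0]hexane-1-carboxylate F1 by the same two-ring closure. Reagent 5 with catalytic CuI opens it to methyl (4R)-4-[(3,4-dimethoxyphenyl)methyl]-2-oxooxolane-3-carboxylate F2. LiOH followed by HCl gives (4R)-4-[(3,4-dimethoxyphenyl)methyl]-2-oxooxolane-3-carboxylic acid F3. A decarboxylative Knoevenagel (Doebner-type) condensation of F3 with unprotected vanillin (piperidine, pyridine, 90 °C) then installs the E-arylidene and comes back to the route at 9.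

Step 2 is next. The phosphonate activates the cyclopropane less than an ester does, and the aryl copper species may add to the lactone carbonyl instead. The fallback sets out from 4 and separates ring opening from arylation. MgI2 in THF, quenched cold with AcOH, opens the cyclopropane with iodide to give diethyl [(4S)-4-(iodomethyl)-2-oxooxolan-3-yl]phosphonate F4. A nickel-catalysed reductive cross-electrophile coupling of F4 with 4-bromoveratrole (NiI2·glyme, 4,4'-di-tert-butyl-2,2'-bipyridine, Zn, DMA, 60 °C) then forms the benzylic bond under base-free conditions and comes back to the route at 6.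

Step 3 is third. The tertiary phosphonate carbanion may react sluggishly with the electron-rich aldehyde or give E/Z mixtures. The fallback sets out from 6 and moves the aryl introduction to a C–H arylation. Olefination with aqueous formaldehyde and K2CO3, which is reliable for such phosphono lactones, gives (4R)-4-[(3,4-dimethoxyphenyl)methyl]-3-methylideneoxolan-2-one F5. A ligand-free Heck arylation of F5 with 4-iodo-2-methoxyphenol (Pd(OAc)2, KOAc, Bu4NCl, DMF, 80 °C) then delivers the E-arylidene lactone with the free phenol and comes back to the route at 9.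

**Further compounds**
F1 | step 1 | methyl (1S,5R)-2-oxo-3-oxabicyclo[3.1.0]hexane-1-carboxylate | O=C1OC[C@@H]2C[C@]12C(=O)OC
F2 | step 1 | methyl (4R)-4-[(3,4-dimethoxyphenyl)methyl]-2-oxooxolane-3-carboxylate (C3 epimers) | COC(=O)C1C(=O)OC[C@@H]1Cc1ccc(OC)c(OC)c1
F3 | step 1 | (4R)-4-[(3,4-dimethoxyphenyl)methyl]-2-oxooxolane-3-carboxylic acid (C3 epimers) | OC(=O)C1C(=O)OC[C@@H]1Cc1ccc(OC)c(OC)c1
F4 | step 2 | diethyl [(4S)-4-(iodomethyl)-2-oxooxolan-3-yl]phosphonate (C3 epimers) | CCOP(=O)(OCC)C1C(=O)OC[C@@H]1CI
F5 | step 3 | (4R)-4-[(3,4-dimethoxyphenyl)methyl]-3-methylideneoxolan-2-one | C=C1C(=O)OC[C@@H]1Cc1ccc(OC)c(OC)c1
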